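**Plan**
Retrosynthesis: the senecioate is cut at the C2–O acyl bond; the C13 vinyl carbinol goes back to a (13E)-allylic alcohol (asymmetric epoxidation, reductive epoxide opening); rings A and B are opened together at C4–C5 and C9–C10, with the C7=C8 alkene traced to a phenylsulfonyl group on C7; the acyclic tetraene is cut at C6–C7 (sulfone alkylation) into a C10 allylic bromide and a C10 allyl sulfone.
Forward: the bromide is built from (R)-epichlorohydrin (isopropenyl Grignard, acetylide, carboalumination) and the sulfone from geranyl acetate; they are joined at C6–C7; one radical cascade then closes ring A (C4–C5), closes ring B (C9–C10) and ejects the sulfonyl group to leave C7=C8; the side-chain carbinol and the ester follow.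
Enabling feature: C4, C10 and C8 each carry a methyl group and lie 1,5 to an alkene terminus along the chain (C4···C5=C10, C10···C9=C8), so three tertiary radicals can relay from the gem-dimethyl carbon C4 through rings A and B; C7 is β to the last radical (C8), so a leaving group there fixes the alkene position.
Stereochemistry: C2 comes from (R)-epichlorohydrin; C5, C10 and C9 are relayed from C2 in the cascade (equatorial C2 silyloxy group in a chair–chair transition state, (E)-alkenes); C13 comes from a Sharpless asymmetric epoxidation with L-(+)-diethyl tartrate.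

Key step: step 10

Remark: labdane numbering is used only as a locant system (C1–C10 decalin, C11–C16 side chain on C9, C17 on C8, C20 on C10) with explicit CIP descriptors, and compound 16 is carried as both epimers at the sulfonyl-bearing carbon C7, a centre that step 10 erases.

Step 1
Reactants: 1 (R)-epichlorohydrin
Product: 3 (R)-2-(2-methylprop-2-en-1-yl)oxirane, via chlorohydrin 2 (not isolated)
Conditions: CH2=C(CH3)MgBr, CuBr·SMe2 (10 mol%), THF, −40 °C; aq. work-up; then NaOH, Et2O, rt
Reagents that add atoms: isopropenylmagnesium bromide, C=C(C)[Mg]Br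
Why: Copper-catalysed Grignard opening of the epoxide at its CH2 terminus (SN2) and Williamson-type closure of the chlorohydrin never touch the C–O bond of the stereocentre, so the (R) configuration of the future C2 is carried over from the chiral pool.

Step 2
Reactants: 3 (R)-2-(2-methylprop-2-en-1-yl)oxirane
Product: 4 (R)-6-methylhept-6-en-1-yn-4-ol
Conditions: HC≡CLi·H2NCH2CH2NH2, DMSO, 0 °C to rt
Reagents that add atoms: lithium acetylide (ethylenediamine complex), [Li]C#C
Why: SN2 opening of the terminal epoxide by acetylide at the unsubstituted carbon should give the homopropargylic alcohol with the stereocentre untouched.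

Step 3
Reactants: 4 (R)-6-methylhept-6-en-1-yn-4-ol
Product: 5 (R)-tert-butyldimethyl[(6-methylhept-6-en-1-yn-4-yl)oxy]silane
Conditions: TBSCl, imidazole, DMF, rt
Reagents that add atoms: tert-butyldimethylsilyl chloride, CC(C)(C)[Si](C)(C)Cl
Why: Standard silylation masks the alcohol from the organometallic steps and installs the bulky group that later sits equatorial and steers the cascade.

Step 4
Reactants: 5 (R)-tert-butyldimethyl[(6-methylhept-6-en-1-yn-4-yl)oxy]silane
Product: 8 (2E,5R)-5-[(tert-butyldimethylsilyl)oxy]-3,7-dimethylocta-2,7-dien-1-ol, via alkenylalane 6 (not isolated), via lithium alkenylaluminate 7 (not isolated)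
Conditions: Me3Al (3 equiv), Cp2ZrCl2 (0.25 equiv), CH2Cl2, 0 °C to rt; then n-BuLi, THF, −78 °C; (CH2O)n, −78 °C to rt
Reagents that add atoms: trimethylaluminium, C[Al](C)C; paraformaldehyde (formaldehyde source), C=O
Why: Negishi carboalumination adds methyl and aluminium syn across the terminal alkyne (methyl to the internal carbon) and the derived aluminate adds to formaldehyde with retention of geometry, which should fix the (E)-C5=C10 alkene while the 1,1-disubstituted alkene stays inert.

Step 5
Reactants: 8 (2E,5R)-5-[(tert-butyldimethylsilyl)oxy]-3,7-dimethylocta-2,7-dien-1-ol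
Product: 9 (4R,6E)-[(8-bromo-2,6-dimethylocta-1,6-dien-4-yl)oxy](tert-butyl)dimethylsilane
Conditions: CBr4, PPh3, CH2Cl2, 0 °C
Reagents that add atoms: carbon tetrabromide, BrC(Br)(Br)Br
Why: Appel bromination of the primary allylic alcohol by SN2 displacement should keep the (E)-alkene and the silyl ether.

Step 6
Reactants: 10 geranyl acetate
Product: 11 (2E,6E)-8-hydroxy-3,7-dimethylocta-2,6-dien-1-yl acetate
Conditions: SeO2 (0.1 equiv), t-BuOOH (70% aq., 3 equiv), salicylic acid (0.1 equiv), CH2Cl2, rt
Reagents that add atoms: tert-butyl hydroperoxide (terminal oxidant, oxygen relayed by SeO2), CC(C)(C)OO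
Why: Selenium dioxide allylic oxidation (ene reaction, then [2,3]-sigmatropic shift) should hydroxylate the (E)-methyl group of the electron-richer distal alkene, the proximal alkene being deactivated by the allylic acetate.

Step 7
Reactants: 11 (2E,6E)-8-hydroxy-3,7-dimethylocta-2,6-dien-1-yl acetate
Product: 13 (2E,6E)-3,7-dimethyl-8-(phenylsulfonyl)octa-2,6-dien-1-yl acetate, via allylic mesylate 12 (not isolated)
Conditions: MsCl, Et3N, CH2Cl2, −40 °C; then PhSO2Na, DMF, rt
Reagents that add atoms: sodium benzenesulfinate, [Na+].[O-]S(=O)c1ccccc1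
Why: Mesylation of the primary allylic alcohol and SN2 S-alkylation of the soft sulfinate anion should give the primary allyl sulfone with the (E)-alkene intact.

Step 8
Reactants: 13 (2E,6E)-3,7-dimethyl-8-(phenylsulfonyl)octa-2,6-dien-1-yl acetate
Product: 14 (2E,6E)-3,7-dimethyl-8-(phenylsulfonyl)octa-2,6-dien-1-ol
Conditions: K2CO3 (0.2 equiv), MeOH, rt
Reagents that add atoms: none
Why: Base-catalysed transesterification (methanolysis) removes the acetate and leaves the sulfone untouched.

Step 9
Reactants: 14 (2E,6E)-3,7-dimethyl-8-(phenylsulfonyl)octa-2,6-dien-1-ol; 9 (4R,6E)-[(8-bromo-2,6-dimethylocta-1,6-dien-4-yl)oxy](tert-butyl)dimethylsilane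
Product: 16 (2E,6E,10E,13R)-13-[(tert-butyldimethylsilyl)oxy]-3,7,11,15-tetramethyl-8-(phenylsulfonyl)hexadeca-2,6,10,15-tetraen-1-ol, via dilithio sulfone 15 (not isolated)
Conditions: 14, n-BuLi (2.1 equiv), THF/DMPU, −78 °C; then 9, −78 to −30 °C
Reagents that add atoms: none
Why: In this Julia-type sulfone alkylation the α-sulfonyl allylic carbanion of the dianion is far more nucleophilic than the alkoxide and should displace the primary allylic bromide by SN2 at the carbon α to sulfur, forming C6–C7 with all (E)-alkenes retained; the new C7 centre is uncontrolled and need not be controlled.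

Step 10
Reactants: 16 (2E,6E,10E,13R)-13-[(tert-butyldimethylsilyl)oxy]-3,7,11,15-tetramethyl-8-(phenylsulfonyl)hexadeca-2,6,10,15-tetraen-1-ol
Product: 17 (2R,5R,9R,10R)-2-[(tert-butyldimethylsilyl)oxy]labda-7,13E-dien-15-ol
Conditions: Fe(acac)3 (0.5 equiv), PhSiH3 (3 equiv), EtOH/(CH2OH)2 9:1, 0.01 M, Ar, 40 °C
Reagents that add atoms: none
Why: Proposed new method: an iron hydride formed from Fe(acac)3 and PhSiH3 should transfer a hydrogen atom to the CH2 terminus of the 1,1-disubstituted (isopropenyl) alkene; the tertiary C4 radical should add to C5 of the (E)-C5=C10 alkene (ring A, 6-endo-trig, the C4–C5 bond), the tertiary C10 radical should add to C9 of the (E)-allyl sulfone (ring B, 6-endo-trig), and the C8 radical should expel the phenylsulfonyl radical from C7 by β-scission, which writes the C7=C8 double bond, the sulfonyl radical being reduced to sulfinate by divalent iron so that trivalent iron is returned. The closest known reaction types are the Fe(acac)3/PhSiH3 hydrogen-atom-transfer radical bicyclization of polyenes that ends on an electron-poor alkene and the radical allylation by addition–fragmentation on allyl sulfones; their union in one cascade is the new element. C5 is set by a chair transition state for ring A in which the C2 silyloxy group is equatorial (an axial group would clash with the pseudo-axial C4 methyl), so the C2 centre selects the alkene face; C10 follows from the (E)-C5=C10 geometry and trans-decalin chair–chair closure, and C9 from the (E)-C8=C9 geometry, which leaves C11 equatorial. The step needs hydrogen-atom transfer to the isopropenyl group only (1,1-disubstituted alkenes accept hydrogen atoms faster than trisubstituted ones), 6-endo rather than 5-exo closure (attack at the less substituted alkene carbon gives a tertiary radical and avoids a bond between two quaternary carbons), and fragmentation before hydrogen capture (high dilution and the weak C–S bond β to the radical); both C7 epimers converge on the same alkene.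

Step 11
Reactants: 17 (2R,5R,9R,10R)-2-[(tert-butyldimethylsilyl)oxy]labda-7,13E-dien-15-ol
Product: 18 (2R,5R,9R,10R,13S,14S)-2-[(tert-butyldimethylsilyl)oxy]-13,14-epoxylabd-7-en-15-ol
Conditions: Ti(OiPr)4 (0.1 equiv), L-(+)-diethyl tartrate (0.12 equiv), t-BuOOH (2 equiv, isooctane), 4 Å MS, CH2Cl2, −20 °C
Reagents that add atoms: tert-butyl hydroperoxide, CC(C)(C)OO
Why: In the Sharpless asymmetric epoxidation the titanium–L-(+)-tartrate complex binds the allylic hydroxyl and should deliver oxygen to the face of the (13E)-alkene that gives the (13S,14S)-epoxide under reagent control, while the C7=C8 alkene, which has no allylic hydroxyl, is left alone.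

Step 12
Reactants: 18 (2R,5R,9R,10R,13S,14S)-2-[(tert-butyldimethylsilyl)oxy]-13,14-epoxylabd-7-en-15-ol
Product: 20 (2R,5R,9R,10R,13S)-2-[(tert-butyldimethylsilyl)oxy]labda-7,14-dien-13-ol, via epoxy iodide 19 (not isolated)
Conditions: PPh3, I2, imidazole, THF, 0 °C; then Zn dust, AcOH, EtOH, rt
Reagents that add atoms: none
Why: Appel-type iodination of the primary alcohol, then zinc insertion into the C–I bond and β-elimination with opening of the epoxide (reductive elimination of a 2,3-epoxy iodide), should give the tertiary allylic alcohol, and since the C13–O bond is never broken C13 stays (S).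

Step 13
Reactants: 20 (2R,5R,9R,10R,13S)-2-[(tert-butyldimethylsilyl)oxy]labda-7,14-dien-13-ol
Product: 21 (2R,5R,9R,10R,13S)-labda-7,14-diene-2,13-diol
Conditions: TBAF, THF, rt
Reagents that add atoms: none
Why: Fluoride-induced desilylation, driven by the strong Si–F bond, frees the C2 hydroxyl without touching the tertiary allylic alcohol or the alkenes.

Step 14
Reactants: 21 (2R,5R,9R,10R,13S)-labda-7,14-diene-2,13-diol; 22 3-methylbut-2-enoic acid
Product: 23 (2R,5R,9R,10R,13S)-13-hydroxylabda-7,14-dien-2-yl 3-methylbut-2-enoate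
Conditions: DCC, DMAP (0.1 equiv), CH2Cl2, 0 °C to rt
Reagents that add atoms: none
Why: In this Steglich esterification the equatorial secondary C2 hydroxyl is acylated while the hindered tertiary allylic C13 hydroxyl should not react, and carbodiimide activation avoids the ketene pathway that deconjugates senecioyl chloride.

**Compound list**
1 | (R)-epichlorohydrin | ClC[C@H]1CO1 | starting material
2 | (R)-1-chloro-4-methylpent-4-en-2-ol | C=C(C)C[C@@H](O)CCl | intermediate
3 | (R)-2-(2-methylprop-2-en-1-yl)oxirane | C=C(C)C[C@@H]1CO1 | intermediate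
4 | (R)-6-methylhept-6-en-1-yn-4-ol | C=C(C)C[C@@H](O)CC#C | intermediate
5 | (R)-tert-butyldimethyl[(6-methylhept-6-en-1-yn-4-yl)oxy]silane | C=C(C)C[C@@H](O[Si](C)(C)C(C)(C)C)CC#C | intermediate
6 | [(1E,4R)-4-[(tert-butyldimethylsilyl)oxy]-2,6-dimethylhepta-1,6-dien-1-yl]dimethylalane | C=C(C)C[C@@H](O[Si](C)(C)C(C)(C)C)C/C(C)=C/[Al](C)C | intermediate
7 | lithium butyl[(1E,4R)-4-[(tert-butyldimethylsilyl)oxy]-2,6-dimethylhepta-1,6-dien-1-yl]dimethylaluminate | C=C(C)C[C@@H](O[Si](C)(C)C(C)(C)C)C/C(C)=C/[Al-](C)(C)CCCC.[Li+] | intermediate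
8 | (2E,5R)-5-[(tert-butyldimethylsilyl)oxy]-3,7-dimethylocta-2,7-dien-1-ol | C=C(C)C[C@@H](O[Si](C)(C)C(C)(C)C)C/C(C)=C/CO | intermediate
9 | (4R,6E)-[(8-bromo-2,6-dimethylocta-1,6-dien-4-yl)oxy](tert-butyl)dimethylsilane | C=C(C)C[C@@H](O[Si](C)(C)C(C)(C)C)C/C(C)=C/CBr | intermediate
10 | geranyl acetate, (2E)-3,7-dimethylocta-2,6-dien-1-yl acetate | CC(C)=CCC/C(C)=C/COC(C)=O | starting material
11 | (2E,6E)-8-hydroxy-3,7-dimethylocta-2,6-dien-1-yl acetate | OC/C(C)=C/CC/C(C)=C/COC(C)=O | intermediate
12 | (2E,6E)-3,7-dimethyl-8-[(methylsulfonyl)oxy]octa-2,6-dien-1-yl acetate | CS(=O)(=O)OC/C(C)=C/CC/C(C)=C/COC(C)=O | intermediate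
13 | (2E,6E)-3,7-dimethyl-8-(phenylsulfonyl)octa-2,6-dien-1-yl acetate | O=S(=O)(C/C(C)=C/CC/C(C)=C/COC(C)=O)c1ccccc1 | intermediate
14 | (2E,6E)-3,7-dimethyl-8-(phenylsulfonyl)octa-2,6-dien-1-ol | O=S(=O)(C/C(C)=C/CC/C(C)=C/CO)c1ccccc1 | intermediate
15 | dilithium salt of 14 (alkoxide and α-sulfonyl allylic carbanion) | [Li+].[Li+].[O-]C/C=C(\C)CC/C=C(\C)[CH-]S(=O)(=O)c1ccccc1 | intermediate
16 | (2E,6E,10E,13R)-13-[(tert-butyldimethylsilyl)oxy]-3,7,11,15-tetramethyl-8-(phenylsulfonyl)hexadeca-2,6,10,15-tetraen-1-ol, both epimers at C8 of the chain (labdane C7) | C=C(C)C[C@@H](O[Si](C)(C)C(C)(C)C)C/C(C)=C/CC(S(=O)(=O)c1ccccc1)/C(C)=C/CC/C(C)=C/CO | intermediate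
17 | (2R,5R,9R,10R)-2-[(tert-butyldimethylsilyl)oxy]labda-7,13E-dien-15-ol | OC/C=C(\C)CC[C@@H]1C(C)=CC[C@@H]2C(C)(C)C[C@@H](O[Si](C)(C)C(C)(C)C)C[C@@]12C | intermediate
18 | (2R,5R,9R,10R,13S,14S)-2-[(tert-butyldimethylsilyl)oxy]-13,14-epoxylabd-7-en-15-ol | OC[C@@H]1O[C@@]1(C)CC[C@@H]2C(C)=CC[C@@H]3C(C)(C)C[C@@H](O[Si](C)(C)C(C)(C)C)C[C@@]23C | intermediate
19 | (2R,5R,9R,10R,13S,14R)-tert-butyl[(13,14-epoxy-15-iodolabd-7-en-2-yl)oxy]dimethylsilane | IC[C@@H]1O[C@@]1(C)CC[C@@H]2C(C)=CC[C@@H]3C(C)(C)C[C@@H](O[Si](C)(C)C(C)(C)C)C[C@@]23C | intermediate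
20 | (2R,5R,9R,10R,13S)-2-[(tert-butyldimethylsilyl)oxy]labda-7,14-dien-13-ol | C=C[C@@](C)(O)CC[C@@H]1C(C)=CC[C@@H]2C(C)(C)C[C@@H](O[Si](C)(C)C(C)(C)C)C[C@@]12C | intermediate
21 | (2R,5R,9R,10R,13S)-labda-7,14-diene-2,13-diol | C=C[C@@](C)(O)CC[C@@H]1C(C)=CC[C@@H]2C(C)(C)C[C@@H](O)C[C@@]12C | intermediate
22 | 3-methylbut-2-enoic acid (senecioic acid) | CC(C)=CC(=O)O | starting material
23 | (2R,5R,9R,10R,13S)-13-hydroxylabda-7,14-dien-2-yl 3-methylbut-2-enoate; systematic: (2R,4aR,8R,8aR)-8-[(3S)-3-hydroxy-3-methylpent-4-en-1-yl]-4,4,7,8a-tetramethyl-1,2,3,4,4a,5,8,8a-octahydronaphthalen-2-yl 3-methylbut-2-enoate | C=C[C@@](C)(O)CC[C@@H]1C(C)=CC[C@@H]2C(C)(C)C[C@@H](OC(=O)C=C(C)C)C[C@@]12C | target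

**Step count and risks**
Total steps: 14. Longest linear sequence: 11 (steps 1–5 and 9–14).

Most likely to fail:

1. Step 10 (bears the label). The cascade may be cut short by hydrogen capture at the C4 or C10 radical before ring closure, hydrogen-atom transfer may reach a trisubstituted alkene, or a sulfonyl-radical chain may shift the allyl sulfone. Fallback with known chemistry, setting out from 16 and coming back at 17: acetylation (Ac2O, pyridine) should give the sulfonyl tetraenyl acetate F1. Oxidation of its α-sulfonyl carbanion (LDA, THF, −78 °C; MoO5·pyridine·HMPA) should give the (E)-α-methyl enone F2. The same Fe(acac)3/PhSiH3 conditions then run a hydrogen-atom-transfer radical bicyclization that ends by Giese addition of the C10 radical to C9 of the enone, a termination with direct precedent for polyene bicyclizations, and should give the 7-oxo decalin acetate F3. The more substituted enol triflate F4 (Tf2O, 2,6-di-tert-butyl-4-methylpyridine, CH2Cl2) is reduced with formate under catalysis by zerovalent palladium (Pd(OAc)2, PPh3, HCO2H, Bu3N, DMF) to the Δ7 acetate F5, and methanolysis (K2CO3, MeOH) returns 17.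

2. Step 4. Carbometalation may stall, or the alkenylalane may be protonated before it captures formaldehyde, leaving a 1,1-disubstituted alkene instead of the allylic alcohol. Fallback setting out from 5 and coming back at 8: lithiation and paraformaldehyde (n-BuLi, THF, −78 °C; (CH2O)n) should give the propargylic alcohol F6. Hydroxyl-directed trans-hydroalumination and iodinolysis (NaAlH2(OCH2CH2OMe)2, THF, 0 °C; then I2, −78 °C) should give the (Z)-3-iodo allylic alcohol F7. Me2CuLi (Et2O, 0 °C) then replaces iodine by methyl with retention and returns 8.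

3. Step 9. The dianion may aggregate or dissolve poorly, may act as a base on the allylic bromide (elimination), or may react through oxygen or the γ-carbon. Fallback setting out from 14 (with 9) and coming back at 16: the hydroxyl is masked first (TBSCl, imidazole) to give the silyl ether sulfone F8. Its mono-anion (n-BuLi, 1.05 equiv, THF/DMPU, −78 °C) is alkylated with 9 to give the bis-silyl sulfone F9. Selective cleavage of the primary allylic silyl ether (HF·pyridine, pyridine, THF, 0 °C) returns 16.

**Further compounds**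
F1 | step 10 | (2E,6E,10E,13R)-13-[(tert-butyldimethylsilyl)oxy]-3,7,11,15-tetramethyl-8-(phenylsulfonyl)hexadeca-2,6,10,15-tetraen-1-yl acetate (both C8 epimers) | C=C(C)C[C@@H](O[Si](C)(C)C(C)(C)C)C/C(C)=C/CC(S(=O)(=O)c1ccccc1)/C(C)=C/CC/C(C)=C/COC(C)=O
F2 | step 10 | (2E,6E,10E,13R)-13-[(tert-butyldimethylsilyl)oxy]-3,7,11,15-tetramethyl-8-oxohexadeca-2,6,10,15-tetraen-1-yl acetate | C=C(C)C[C@@H](O[Si](C)(C)C(C)(C)C)C/C(C)=C/CC(=O)/C(C)=C/CC/C(C)=C/COC(C)=O
F3 | step 10 | (2R,5R,9R,10S)-2-[(tert-butyldimethylsilyl)oxy]-7-oxolabd-13E-en-15-yl acetate (both C8 epimers) | CC(=O)OC/C=C(\C)CC[C@@H]1C(C)C(=O)C[C@@H]2C(C)(C)C[C@@H](O[Si](C)(C)C(C)(C)C)C[C@@]12C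
F4 | step 10 | (2R,5R,9S,10R)-2-[(tert-butyldimethylsilyl)oxy]-7-[(trifluoromethylsulfonyl)oxy]labda-7,13E-dien-15-yl acetate | CC(=O)OC/C=C(\C)CC[C@@H]1C(C)=C(OS(=O)(=O)C(F)(F)F)C[C@@H]2C(C)(C)C[C@@H](O[Si](C)(C)C(C)(C)C)C[C@@]12C
F5 | step 10 | (2R,5R,9R,10R)-2-[(tert-butyldimethylsilyl)oxy]labda-7,13E-dien-15-yl acetate | CC(=O)OC/C=C(\C)CC[C@@H]1C(C)=CC[C@@H]2C(C)(C)C[C@@H](O[Si](C)(C)C(C)(C)C)C[C@@]12C
F6 | step 4 | (R)-5-[(tert-butyldimethylsilyl)oxy]-7-methyloct-7-en-2-yn-1-ol | C=C(C)C[C@@H](O[Si](C)(C)C(C)(C)C)CC#CCO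
F7 | step 4 | (2Z,5R)-5-[(tert-butyldimethylsilyl)oxy]-3-iodo-7-methylocta-2,7-dien-1-ol | C=C(C)C[C@@H](O[Si](C)(C)C(C)(C)C)C/C(I)=C/CO
F8 | step 9 | tert-butyl{[(2E,6E)-3,7-dimethyl-8-(phenylsulfonyl)octa-2,6-dien-1-yl]oxy}dimethylsilane | O=S(=O)(C/C(C)=C/CC/C(C)=C/CO[Si](C)(C)C(C)(C)C)c1ccccc1
F9 | step 9 | (2E,6E,10E,13R)-1,13-bis[(tert-butyldimethylsilyl)oxy]-3,7,11,15-tetramethyl-8-(phenylsulfonyl)hexadeca-2,6,10,15-tetraene (both C8 epimers) | C=C(C)C[C@@H](O[Si](C)(C)C(C)(C)C)C/C(C)=C/CC(S(=O)(=O)c1ccccc1)/C(C)=C/CC/C(C)=C/CO[Si](C)(C)C(C)(C)C
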